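**Plan**

1. Retrosynthesis first removes the four O–benzyl bonds, then opens the apigenin pyranone at O1''–C2'' and at the Cα–Cβ bond of its chalcone, giving an aryl aldehyde and a 2-hydroxyacetophenone.
2. In the acacetin half, C7–O is traced back to C7–F; the pyranone is cut at O1–C8a (fluoride displacement by a diketone enolate), then at C2–C3 (enolate aroylation) and C4–C4a (aryllithium acetylation). The diaryl ether is cut at O–C4''' (SNAr on 4-fluorobenzaldehyde) and C8–O comes from a boronate oxidation.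
3. Enabling feature: O1 is bonded to C8a, which is ortho to C4a and its C4 acyl group. Before ring C exists, ring A (a 5-benzyloxy-2-aryloxy-1,3-difluorobenzene) has a mirror plane through C8 and C5, so C8a and C7 can both be C–F and the two C–H sites (future C4a and C6) are identical.
4. Forward order: ring A is oxygenated and joined to the future ring B of the apigenin half; ring C of the acacetin half closes next; C7–F becomes C7–OBn; ring C of the apigenin half closes last by chalcone oxidation. Ring A of apigenin arrives intact in the acetophenone.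
5. Stereochemistry: the target has no stereocentre. The only stereo-element on the way is the E-alkene of the chalcone, set thermodynamically and removed on oxidation.

Key step: step 7

Remark: unprimed locants refer to the acacetin chromone, double primes to the apigenin chromone and triple primes to the apigenin phenyl ring. 1,3-Diketones are drawn as diketo tautomers although the chelated enols should dominate.

**Route**

Step 1
Reactants: 1 3,5-difluorophenol; 2 benzyl bromide
Product: 3 1-(benzyloxy)-3,5-difluorobenzene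
Conditions: BnBr, K2CO3, DMF, rt
Reagents that add atoms: benzyl bromide, BrCc1ccccc1
Why: Williamson ether synthesis; the acidic difluorophenol is fully deprotonated by carbonate and the phenoxide has only one nucleophilic site for SN2 attack on benzyl bromide.

Step 2
Reactants: 3 1-(benzyloxy)-3,5-difluorobenzene
Product: 6 4-(benzyloxy)-2,6-difluorophenol, via 4-(benzyloxy)-2,6-difluorophenyllithium 4 (not isolated), via dimethyl 4-(benzyloxy)-2,6-difluorophenylboronate 5 (not isolated)
Conditions: n-BuLi, THF, −78 °C; B(OMe)3, −78 °C → rt; then 30% H2O2, AcOH, 0 °C → rt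
Reagents that add atoms: hydrogen peroxide, OO
Why: Directed ortho-metalation at the C–H flanked by both fluorines (the most acidic ring position), then borylation and peroxide oxidation with aryl migration from boron to oxygen should give the phenol; holding −78 °C until the borate is added avoids LiF loss to an aryne.

Step 3
Reactants: 6 4-(benzyloxy)-2,6-difluorophenol; 7 4-fluorobenzaldehyde
Product: 8 4-[4-(benzyloxy)-2,6-difluorophenoxy]benzaldehyde
Conditions: K2CO3, DMF, 110 °C
Reagents that add atoms: 4-fluorobenzaldehyde, O=Cc1ccc(F)cc1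
Why: Intermolecular SNAr; the para-formyl group stabilises the Meisenheimer adduct of 4-fluorobenzaldehyde, whereas the fluorines of the phenoxide ring carry no acceptor and stay untouched.

Step 4
Reactants: 8 4-[4-(benzyloxy)-2,6-difluorophenoxy]benzaldehyde; 9 ethylene glycol
Product: 10 2-{4-[4-(benzyloxy)-2,6-difluorophenoxy]phenyl}-1,3-dioxolane
Conditions: HO(CH2)2OH, p-TsOH (cat.), toluene, reflux, Dean–Stark
Reagents that add atoms: ethylene glycol, OCCO
Why: Acid-catalysed acetalisation with azeotropic removal of water masks the aldehyde against the organolithium chemistry that follows.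

Step 5
Reactants: 10 2-{4-[4-(benzyloxy)-2,6-difluorophenoxy]phenyl}-1,3-dioxolane; 11 N-methoxy-N-methylacetamide
Product: 13 1-{6-(benzyloxy)-3-[4-(1,3-dioxolan-2-yl)phenoxy]-2,4-difluorophenyl}ethan-1-one, via ring A aryllithium 12 (not isolated)
Conditions: n-BuLi, THF, −78 °C; then MeC(O)N(OMe)Me, −78 → 0 °C; aq NH4Cl
Reagents that add atoms: N-methoxy-N-methylacetamide, CC(=O)N(C)OC
Why: Directed ortho-metalation at either of the two equivalent ring A C–H positions (each between F and OBn, so only one product is possible), followed by Weinreb amide acylation, whose chelated tetrahedral adduct stops at the ketone.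

Step 6
Reactants: 13 1-{6-(benzyloxy)-3-[4-(1,3-dioxolan-2-yl)phenoxy]-2,4-difluorophenyl}ethan-1-one; 14 4-methoxybenzoyl chloride
Product: 15 1-{6-(benzyloxy)-3-[4-(1,3-dioxolan-2-yl)phenoxy]-2,4-difluorophenyl}-3-(4-methoxyphenyl)propane-1,3-dione
Conditions: LiN(SiMe3)2 (2.2 equiv), THF, −78 °C; then 4-MeOC6H4COCl, −78 → 0 °C; aq NH4Cl
Reagents that add atoms: 4-methoxybenzoyl chloride, COc1ccc(cc1)C(Cl)=O
Why: Claisen-type C-aroylation of the lithium enolate of the methyl ketone; the second equivalent of amide base deprotonates the diketone as it forms, which prevents double acylation, and the low temperature keeps the ortho fluorine intact.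

Step 7
Reactants: 15 1-{6-(benzyloxy)-3-[4-(1,3-dioxolan-2-yl)phenoxy]-2,4-difluorophenyl}-3-(4-methoxyphenyl)propane-1,3-dione
Product: 16 5-(benzyloxy)-8-[4-(1,3-dioxolan-2-yl)phenoxy]-7-fluoro-2-(4-methoxyphenyl)-4H-chromen-4-one
Conditions: K2CO3, DMF, 80 °C
Reagents that add atoms: none
Why: K2CO3 deprotonates the 1,3-diketone, and the enolate oxygen on the anisoyl side adds to the fluorine-bearing carbon ortho to the aryl ketone (future C8a), giving a Meisenheimer anion delocalised into the C4 carbonyl; loss of fluoride then forms the O1–C8a bond. The closest known reaction type is the base-mediated intramolecular SNAr of 1-(2-fluoroaryl)-1,3-diketones to flavones. Ring C closes by a six-membered addition–elimination, 6-exo-trig when counted on the C8a–C8 π bond of the arene. No stereocentre is formed. Two selectivities are needed: between the two C–F bonds, decided by reach, because the enolate oxygen can form a six-membered transition state only with the ortho fluorine while the para fluorine (future C7) is too far; and between the ortho C–F and ortho C–OBn carbons, decided by the much faster addition to a fluorinated carbon and the poor leaving ability of benzyloxide. Since closure is possible only at a C–F carbon, the aryloxy group must end at C8 and the 6-aryloxy isomer cannot arise.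

Step 8
Reactants: 16 5-(benzyloxy)-8-[4-(1,3-dioxolan-2-yl)phenoxy]-7-fluoro-2-(4-methoxyphenyl)-4H-chromen-4-one; 17 benzyl alcohol
Product: 18 5,7-bis(benzyloxy)-8-[4-(1,3-dioxolan-2-yl)phenoxy]-2-(4-methoxyphenyl)-4H-chromen-4-one
Conditions: BnOH, NaH, THF, 0 °C; then 16, 0 → 50 °C
Reagents that add atoms: benzyl alcohol, OCc1ccccc1
Why: Intermolecular SNAr of benzyl oxide at C7, which is para to C4a and so conjugated with the C4 carbonyl; fluoride is the best leaving group for addition–elimination, exchange at C5 would be degenerate, and C8 is not activated.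

Step 9
Reactants: 18 5,7-bis(benzyloxy)-8-[4-(1,3-dioxolan-2-yl)phenoxy]-2-(4-methoxyphenyl)-4H-chromen-4-one
Product: 19 4-{[5,7-bis(benzyloxy)-2-(4-methoxyphenyl)-4-oxo-4H-chromen-8-yl]oxy}benzaldehyde
Conditions: 2 M aq HCl, THF, rt
Reagents that add atoms: water, O
Why: Acid-catalysed acetal hydrolysis; benzyl ethers, the diaryl ether and the flavone are stable to dilute acid at room temperature.

Step 10
Reactants: 20 2,4,6-trihydroxyacetophenone; 2 benzyl bromide
Product: 21 1-[2,4-bis(benzyloxy)-6-hydroxyphenyl]ethan-1-one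
Conditions: BnBr (2.1 equiv), K2CO3, acetone, reflux
Reagents that add atoms: benzyl bromide, BrCc1ccccc1
Why: Williamson benzylation; two of the three hydroxyls react, and the one hydrogen-bonded to the acetyl carbonyl is the least nucleophilic and should remain free.

Step 11
Reactants: 19 4-{[5,7-bis(benzyloxy)-2-(4-methoxyphenyl)-4-oxo-4H-chromen-8-yl]oxy}benzaldehyde; 21 1-[2,4-bis(benzyloxy)-6-hydroxyphenyl]ethan-1-one
Product: 22 (E)-1-[2,4-bis(benzyloxy)-6-hydroxyphenyl]-3-(4-{[5,7-bis(benzyloxy)-2-(4-methoxyphenyl)-4-oxo-4H-chromen-8-yl]oxy}phenyl)prop-2-en-1-one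
Conditions: KOH (50% aq), EtOH/THF, rt; then dilute HCl
Reagents that add atoms: compound 21, CC(=O)c1c(O)cc(OCc2ccccc2)cc1OCc1ccccc1
Why: Claisen–Schmidt aldol condensation between a non-enolisable aryl aldehyde and the acetophenone enolate; E1cB dehydration under equilibrating conditions should give the E-enone.

Step 12
Reactants: 22 (E)-1-[2,4-bis(benzyloxy)-6-hydroxyphenyl]-3-(4-{[5,7-bis(benzyloxy)-2-(4-methoxyphenyl)-4-oxo-4H-chromen-8-yl]oxy}phenyl)prop-2-en-1-one
Product: 23 5,7-bis(benzyloxy)-8-{4-[5,7-bis(benzyloxy)-4-oxo-4H-chromen-2-yl]phenoxy}-2-(4-methoxyphenyl)-4H-chromen-4-one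
Conditions: I2 (0.1 equiv), DMSO, 130 °C
Reagents that add atoms: none
Why: Iodine-catalysed oxidative cyclisation of a 2'-hydroxychalcone (6-endo oxa-Michael closure, α-iodination and HI elimination, with DMSO reoxidising HI); any partial loss of the 5''-benzyl group would not matter because all benzyl groups are removed next.

Step 13
Reactants: 23 5,7-bis(benzyloxy)-8-{4-[5,7-bis(benzyloxy)-4-oxo-4H-chromen-2-yl]phenoxy}-2-(4-methoxyphenyl)-4H-chromen-4-one
Product: 24 5,7-dihydroxy-8-[4-(5,7-dihydroxy-4-oxo-4H-chromen-2-yl)phenoxy]-2-(4-methoxyphenyl)-4H-chromen-4-one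
Conditions: H2 (1 atm), Pd/C (10% palladium on carbon), THF/MeOH, rt
Reagents that add atoms: none
Why: Catalytic hydrogenolysis of the four benzyl aryl ethers; the methyl ether, the diaryl ether and the conjugated pyranone double bonds should survive at atmospheric pressure and room temperature.

**Compound list**

1 | 3,5-difluorophenol | Oc1cc(F)cc(F)c1 | starting material
2 | benzyl bromide | BrCc1ccccc1 | starting material
3 | 1-(benzyloxy)-3,5-difluorobenzene | Fc1cc(F)cc(OCc2ccccc2)c1 | intermediate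
4 | [4-(benzyloxy)-2,6-difluorophenyl]lithium | [Li]c1c(F)cc(OCc2ccccc2)cc1F | intermediate
5 | dimethyl [4-(benzyloxy)-2,6-difluorophenyl]boronate | COB(OC)c1c(F)cc(OCc2ccccc2)cc1F | intermediate
6 | 4-(benzyloxy)-2,6-difluorophenol | Oc1c(F)cc(OCc2ccccc2)cc1F | intermediate
7 | 4-fluorobenzaldehyde | O=Cc1ccc(F)cc1 | starting material
8 | 4-[4-(benzyloxy)-2,6-difluorophenoxy]benzaldehyde | O=Cc1ccc(Oc2c(F)cc(OCc3ccccc3)cc2F)cc1 | intermediate
9 | ethylene glycol | OCCO | starting material
10 | 2-{4-[4-(benzyloxy)-2,6-difluorophenoxy]phenyl}-1,3-dioxolane | Fc1cc(OCc2ccccc2)cc(F)c1Oc1ccc(cc1)C1OCCO1 | intermediate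
11 | N-methoxy-N-methylacetamide | CC(=O)N(C)OC | starting material
12 | {6-(benzyloxy)-3-[4-(1,3-dioxolan-2-yl)phenoxy]-2,4-difluorophenyl}lithium | [Li]c1c(F)c(Oc2ccc(cc2)C2OCCO2)c(F)cc1OCc1ccccc1 | intermediate
13 | 1-{6-(benzyloxy)-3-[4-(1,3-dioxolan-2-yl)phenoxy]-2,4-difluorophenyl}ethan-1-one | CC(=O)c1c(F)c(Oc2ccc(cc2)C2OCCO2)c(F)cc1OCc1ccccc1 | intermediate
14 | 4-methoxybenzoyl chloride | COc1ccc(cc1)C(Cl)=O | starting material
15 | 1-{6-(benzyloxy)-3-[4-(1,3-dioxolan-2-yl)phenoxy]-2,4-difluorophenyl}-3-(4-methoxyphenyl)propane-1,3-dione | COc1ccc(cc1)C(=O)CC(=O)c1c(F)c(Oc2ccc(cc2)C2OCCO2)c(F)cc1OCc1ccccc1 | intermediate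
16 | 5-(benzyloxy)-8-[4-(1,3-dioxolan-2-yl)phenoxy]-7-fluoro-2-(4-methoxyphenyl)-4H-chromen-4-one | COc1ccc(cc1)-c1cc(=O)c2c(OCc3ccccc3)cc(F)c(Oc3ccc(cc3)C3OCCO3)c2o1 | intermediate
17 | benzyl alcohol | OCc1ccccc1 | starting material
18 | 5,7-bis(benzyloxy)-8-[4-(1,3-dioxolan-2-yl)phenoxy]-2-(4-methoxyphenyl)-4H-chromen-4-one | COc1ccc(cc1)-c1cc(=O)c2c(OCc3ccccc3)cc(OCc3ccccc3)c(Oc3ccc(cc3)C3OCCO3)c2o1 | intermediate
19 | 4-{[5,7-bis(benzyloxy)-2-(4-methoxyphenyl)-4-oxo-4H-chromen-8-yl]oxy}benzaldehyde | COc1ccc(cc1)-c1cc(=O)c2c(OCc3ccccc3)cc(OCc3ccccc3)c(Oc3ccc(C=O)cc3)c2o1 | intermediate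
20 | 2,4,6-trihydroxyacetophenone | CC(=O)c1c(O)cc(O)cc1O | starting material
21 | 1-[2,4-bis(benzyloxy)-6-hydroxyphenyl]ethan-1-one | CC(=O)c1c(O)cc(OCc2ccccc2)cc1OCc1ccccc1 | intermediate
22 | (E)-1-[2,4-bis(benzyloxy)-6-hydroxyphenyl]-3-(4-{[5,7-bis(benzyloxy)-2-(4-methoxyphenyl)-4-oxo-4H-chromen-8-yl]oxy}phenyl)prop-2-en-1-one | COc1ccc(cc1)-c1cc(=O)c2c(OCc3ccccc3)cc(OCc3ccccc3)c(Oc3ccc(/C=C/C(=O)c4c(O)cc(OCc5ccccc5)cc4OCc4ccccc4)cc3)c2o1 | intermediate
23 | 5,7-bis(benzyloxy)-8-{4-[5,7-bis(benzyloxy)-4-oxo-4H-chromen-2-yl]phenoxy}-2-(4-methoxyphenyl)-4H-chromen-4-one | COc1ccc(cc1)-c1cc(=O)c2c(OCc3ccccc3)cc(OCc3ccccc3)c(Oc3ccc(cc3)-c3cc(=O)c4c(OCc5ccccc5)cc(OCc5ccccc5)cc4o3)c2o1 | intermediate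
24 | 5,7-dihydroxy-8-[4-(5,7-dihydroxy-4-oxo-4H-chromen-2-yl)phenoxy]-2-(4-methoxyphenyl)-4H-chromen-4-one (CNP0295851.0) | COc1ccc(-c2cc(=O)c3c(O)cc(O)c(Oc4ccc(-c5cc(=O)c6c(O)cc(O)cc6o5)cc4)c3o2)cc1 | target

**Step count and risks**

Total step count: 13. Longest linear sequence: 12 steps (steps 1–9 and 11–13); step 10 is a one-step side branch.

The three steps most likely to fail, in route order:

Step 5. Butyllithium may deprotonate the benzylic CH2 of the benzyl ether (with Wittig rearrangement) or the acetal C–H instead of the ring. The aryllithium may also be quenched by proton transfer from the Weinreb amide, or lose LiF on warming. The fallback avoids deprotonation altogether; it sets out from 8 and returns at 13. NBS in MeCN at rt should brominate the only free position of ring A, ortho to the benzyloxy group, giving 4-[4-(benzyloxy)-3-bromo-2,6-difluorophenoxy]benzaldehyde F1. Stille coupling of this bromide with tributyl(1-ethoxyvinyl)stannane [PdCl2(PPh3)2, toluene, 100 °C] should give the enol ether 4-[4-(benzyloxy)-3-(1-ethoxyethenyl)-2,6-difluorophenoxy]benzaldehyde F2. Hydrolysis with 1 M HCl in THF should then give the keto aldehyde 4-[3-acetyl-4-(benzyloxy)-2,6-difluorophenoxy]benzaldehyde F3. Acetalisation with ethylene glycol 9 (p-TsOH cat., toluene, Dean–Stark) should occur only at the aldehyde, because the ketone sits between two ortho substituents, and this gives 13.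

Step 8. Fluoride displacement on the electron-rich ring A may be slow, and the strongly basic alkoxide may instead add at C2 and open the pyranone. The fallback replaces the alkoxide by a weakly basic oximate and installs the benzyl group by O-alkylation; it sets out from 16 and returns at 18. (E)-Benzaldoxime with K2CO3 in DMSO at 80 °C should displace the C7 fluoride to give the O-aryl oxime (E)-benzaldehyde O-{5-(benzyloxy)-8-[4-(1,3-dioxolan-2-yl)phenoxy]-2-(4-methoxyphenyl)-4-oxo-4H-chromen-7-yl}oxime F4. This should fragment in the flask with loss of benzonitrile to the phenol 5-(benzyloxy)-8-[4-(1,3-dioxolan-2-yl)phenoxy]-7-hydroxy-2-(4-methoxyphenyl)-4H-chromen-4-one F5. Benzylation of this phenol with benzyl bromide 2 and K2CO3 in DMF gives 18.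

Step 11. Concentrated hydroxide may attack C2 of the existing flavone and open or cleave its pyranone during the long aldol reaction, and the poor solubility of 19 may stall the condensation. The fallback builds the second pyranone by acyl transfer instead of aldol chemistry; it sets out from 19 and returns at 23, bypassing 22 and step 12. Pinnick oxidation (NaClO2, NaH2PO4, 2-methylbut-2-ene, t-BuOH/THF/H2O) should give the acid 4-{[5,7-bis(benzyloxy)-2-(4-methoxyphenyl)-4-oxo-4H-chromen-8-yl]oxy}benzoic acid F6. Esterification with phenol 21 (EDC·HCl, DMAP, CH2Cl2) should give the aryl ester 2-acetyl-3,5-bis(benzyloxy)phenyl 4-{[5,7-bis(benzyloxy)-2-(4-methoxyphenyl)-4-oxo-4H-chromen-8-yl]oxy}benzoate F7. Baker–Venkataraman rearrangement with the non-nucleophilic base t-BuOK in THF should give the diketone 1-[2,4-bis(benzyloxy)-6-hydroxyphenyl]-3-(4-{[5,7-bis(benzyloxy)-2-(4-methoxyphenyl)-4-oxo-4H-chromen-8-yl]oxy}phenyl)propane-1,3-dione F8. Cyclodehydration with catalytic p-TsOH in toluene at 90 °C gives 23.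

Further compounds
F1 | step 5 | 4-[4-(benzyloxy)-3-bromo-2,6-difluorophenoxy]benzaldehyde | O=Cc1ccc(Oc2c(F)cc(OCc3ccccc3)c(Br)c2F)cc1
F2 | step 5 | 4-[4-(benzyloxy)-3-(1-ethoxyethenyl)-2,6-difluorophenoxy]benzaldehyde | CCOC(=C)c1c(F)c(Oc2ccc(C=O)cc2)c(F)cc1OCc1ccccc1
F3 | step 5 | 4-[3-acetyl-4-(benzyloxy)-2,6-difluorophenoxy]benzaldehyde | CC(=O)c1c(F)c(Oc2ccc(C=O)cc2)c(F)cc1OCc1ccccc1
F4 | step 8 | (E)-benzaldehyde O-{5-(benzyloxy)-8-[4-(1,3-dioxolan-2-yl)phenoxy]-2-(4-methoxyphenyl)-4-oxo-4H-chromen-7-yl}oxime | COc1ccc(cc1)-c1cc(=O)c2c(OCc3ccccc3)cc(O/N=C/c3ccccc3)c(Oc3ccc(cc3)C3OCCO3)c2o1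
F5 | step 8 | 5-(benzyloxy)-8-[4-(1,3-dioxolan-2-yl)phenoxy]-7-hydroxy-2-(4-methoxyphenyl)-4H-chromen-4-one | COc1ccc(cc1)-c1cc(=O)c2c(OCc3ccccc3)cc(O)c(Oc3ccc(cc3)C3OCCO3)c2o1
F6 | step 11 | 4-{[5,7-bis(benzyloxy)-2-(4-methoxyphenyl)-4-oxo-4H-chromen-8-yl]oxy}benzoic acid | COc1ccc(cc1)-c1cc(=O)c2c(OCc3ccccc3)cc(OCc3ccccc3)c(Oc3ccc(cc3)C(O)=O)c2o1
F7 | step 11 | 2-acetyl-3,5-bis(benzyloxy)phenyl 4-{[5,7-bis(benzyloxy)-2-(4-methoxyphenyl)-4-oxo-4H-chromen-8-yl]oxy}benzoate | CC(=O)c1c(OC(=O)c2ccc(Oc3c(OCc4ccccc4)cc(OCc4ccccc4)c4c(=O)cc(-c5ccc(OC)cc5)oc34)cc2)cc(OCc2ccccc2)cc1OCc1ccccc1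
F8 | step 11 | 1-[2,4-bis(benzyloxy)-6-hydroxyphenyl]-3-(4-{[5,7-bis(benzyloxy)-2-(4-methoxyphenyl)-4-oxo-4H-chromen-8-yl]oxy}phenyl)propane-1,3-dione | O=C(CC(=O)c1c(O)cc(OCc2ccccc2)cc1OCc1ccccc1)c1ccc(Oc2c(OCc3ccccc3)cc(OCc3ccccc3)c3c(=O)cc(-c4ccc(OC)cc4)oc23)cc1
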